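A small charge of substrate is best spent on a set-up chosen in advance, and the closed-flask runs already made allow that choice.

| setting | alder | larch | oak | birch | Tuesday's | Sunday's | Friday's | Wednesday's |
|---|---|---|---|---|---|---|---|---|
| substrate | 20 mM | 20 mM | 20 mM | 40 mM | 20 mM | 20 mM | 20 mM (fed, over 7.50 h) | 20 mM |
| reagent | 14 mM | 20 mM | 31 mM | 14 mM | 14.0 mM (fed, over 7.50 h) | 14.0 mM | 14.0 mM | 14.0 mM |
| capture agent | 2 mM | 2 mM | 2 mM | 2 mM | 2.00 mM | 2.00 mM | 2.00 mM | 2.00 mM |
| remark | run made earlier | run made earlier | run made earlier | run made earlier | all but reagent at the start; reagent goes in evenly over 7.50 h, the run ends at 15 h | one stirred flow tank at steady state, fed with the mixture as stated, mean residence time 15 h | a stirred flask in which substrate is dosed at a steady rate over 7.50 h without added volume, worked up at 15 h | everything together in a closed stirred flask, run for 15 h |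
| time |  |  |  |  | 15 h |  | 15 h | 15 h |

- alder (time / h: target / %, substrate / %): 0.833: 29, 70; 2.50: 56, 33; 4.00: 77, 17; 6.00: 83, 11; 10.0: 92, 1
- larch (time / h: target / %, substrate / %): 1.33: 38, 54; 4.00: 72, 17; 8.00: 86, 4; 10.0: 87, 2; 15.0: 87, 0
- oak (time / h: target / %, substrate / %): 1.33: 34, 54; 2.50: 54, 31; 4.00: 70, 16; 8.00: 79, 1; 15.0: 85, 2
- birch (time / h: target / %, substrate / %): 3.00: 65, 31; 6.00: 81, 8; 10.0: 90, 3; 12.0: 90, 3; 15.0: 91, 1

(readings scatter by 2 percentage points)

- the set-up with the highest amount of target at the outlet or at the end, in percent of the substrate put in ("none" if the first two lie within 2 percentage points) (Tuesday's / Sunday's / Friday's / Wednesday's / none)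
- amount of target at the outlet or at the end, in percent of the substrate put in, Tuesday's
- amount of target at the outlet or at the end, in percent of the substrate put in, Sunday's
- amount of target at the outlet or at the end, in percent of the substrate put in, Friday's
- amount of target at the outlet or at the end, in percent of the substrate put in, Wednesday's

The last row of each table gives a balance: what is neither target nor substrate, set against target, is the substrate lost per substrate converted. Alder reads 0.0761 at 14 mM of reagent. Larch reads 0.149 at 20 mM, and oak reads 0.153 at 31 mM. Those two rows stand about level, but with a scatter of 2 percentage points per reading they cannot be separated. Birch, with twice the substrate of alder, reads 0.0879.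

The summed ratios over the summed charges of reagent give 0.00590 mM⁻¹, the selectivity factor: substrate lost per substrate turned into target, per mM of reagent charged. The charge stands in here for the [reagent] present, which falls during a run, so this is a reckoning from end-of-run readings and not a momentary value. The alder substrate column gives a decay constant of 0.447 h⁻¹.

The comparison then drifts with [reagent]. Wednesday's repeats alder, so its target is 92.4 %. Friday's keeps the reagent charge but leaves some late substrate, giving 91.4 %. Sunday's tank lets substrate escape and gives 81.2 %. In Tuesday's, substrate has a half-life of 1.55 h, shorter than the feed, so it meets a mean [reagent] of 4.18 mM, less than the charge. Putting that mean in the place of the charge gives 97.6 %, higher than the other set-ups.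

The forecast, working from “the substrate-weighted mean reagent”, names Tuesday's best, with 97 % there, 82 % for Sunday's, 92 % for Friday's and 93 % for Wednesday's, figures that differ from those reckoned here.

The flasks give 96.4 % for Tuesday's, 78.7 % for Sunday's, 89.3 % for Friday's and 90.3 % for Wednesday's, so Tuesday's is best.

    substrate + reagent ⇌ intermediate A (K = 730 L mol⁻¹, k = 0.0540 L mol⁻¹ min⁻¹)
    reagent + intermediate A → intermediate B (k = 1.10 L mol⁻¹ min⁻¹)
    substrate → target (k = 0.00630 min⁻¹)
    intermediate B → intermediate C (k = 3.00 × 10⁻⁵ min⁻¹)
    intermediate C → side product (k = 0.00160 min⁻¹)
    capture agent + intermediate B → trapped intermediate (k = 0.0240 L mol⁻¹ min⁻¹)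

Tuesday's falls short of full yield by 3.60 %, where the selectivity factor reckoned 2.40 %. A neighbour of Tuesday's charged with 35 mM of reagent has a mean [reagent] of 10.4 mM; the rule gives 94.2 % and that flask stores 92.2 %. Intermediate B has a half-life of 16 d by its conversion into intermediate C, far longer than the 15 h of the run. It is the resting state of the lost material: Tuesday's ends with 3.24 % of intermediate B against 0.0182 % of side product, and the neighbour ends with 7.30 % of intermediate B.

The readings were computed with made-up constants; noise was put on by code.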